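The plan rests on growing ring A'' of flavone 2 around C6'' instead of forging the crowded C3–C6'' biaryl bond. C6'' lies between the oxygen-bearing carbons C5'' and C7'' and is bonded to C3 of flavone 1; exactly this pattern arises when a siloxyalkyne carrying the flavon-3-yl group undergoes benzannulation with a 3-alkoxycyclobutenone. One thermal operation forms C6''–C7'', C7''–C8'' and C4a''–C5'' and closes ring A''. The precursor is 5,7,4'-trimethoxyflavone bearing a (triisopropylsilyloxy)ethynyl group at C3. The benzyl ether that ends up para to C6'' is later unmasked alone, so that only this oxygen can become O1'' and the 3,6''-linkage is unambiguous.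

Key step: step 7

Assumption: the target SMILES carries no stereodescriptor, so the hindered C3–C6'' axis is treated as configurationally undefined (racemic if rotation proves slow); the carbinol centre made in step 1 is racemic and is removed in step 2.

Step 1
Reactants: 1 2,4,6-trimethoxybenzaldehyde; 2 4-ethynylanisole
Product: 3 1-(2,4,6-trimethoxyphenyl)-3-(4-methoxyphenyl)prop-2-yn-1-ol (racemic)
Conditions: 2, n-BuLi, THF, −78 °C; then 1, −78 → 0 °C; sat. aq. NH4Cl
Reagents that add atoms: none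
Why: Acetylide 1,2-addition to an aryl aldehyde should give the propargylic alcohol, whose single stereocentre is formed racemic and is destroyed in the next step.

Step 2
Reactants: 3 1-(2,4,6-trimethoxyphenyl)-3-(4-methoxyphenyl)prop-2-yn-1-ol
Product: 4 1-(2,4,6-trimethoxyphenyl)-3-(4-methoxyphenyl)prop-2-yn-1-one
Conditions: activated MnO2 (10 equiv), CH2Cl2, rt
Reagents that add atoms: none
Why: MnO2 oxidation of a benzylic-propargylic alcohol is mild and neutral, which suits the acid-sensitive electron-rich carbinol.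

Step 3
Reactants: 4 1-(2,4,6-trimethoxyphenyl)-3-(4-methoxyphenyl)prop-2-yn-1-one
Product: 5 3-iodo-5,7-dimethoxy-2-(4-methoxyphenyl)-4H-chromen-4-one
Conditions: ICl (1.5 equiv), CH2Cl2, −78 °C → rt; aq. Na2S2O3
Reagents that add atoms: iodine monochloride, ClI
Why: ICl-induced 6-endo-dig iodocyclization of an o-methoxyaryl ynone should deliver the 3-iodochromone, since either equivalent ortho methoxy oxygen attacks the iodonium-activated alkyne and chloride demethylates the resulting oxonium ion.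

Step 4
Reactants: 5 3-iodo-5,7-dimethoxy-2-(4-methoxyphenyl)-4H-chromen-4-one; 6 trimethylsilylacetylene
Product: 8 3-ethynyl-5,7-dimethoxy-2-(4-methoxyphenyl)-4H-chromen-4-one, via trimethylsilylalkyne 7 (not isolated)
Conditions: PdCl2(PPh3)2 (5 mol%), CuI (10 mol%), Et3N, DMF, 50 °C; crude through a silica plug, then K2CO3 (0.2 equiv), MeOH–THF, 0 °C → rt
Reagents that add atoms: none
Why: Sonogashira coupling at the sp2 C–I bond of a 3-iodochromone followed by base-catalysed methanolysis of the alkynyl C–Si bond should give the terminal alkyne, with a tertiary amine base chosen to avoid opening the pyranone.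

Step 5
Reactants: 8 3-ethynyl-5,7-dimethoxy-2-(4-methoxyphenyl)-4H-chromen-4-one
Product: 10 5,7-dimethoxy-2-(4-methoxyphenyl)-3-{[(triisopropylsilyl)oxy]ethynyl}-4H-chromen-4-one, via lithium ynolate 9 (not isolated)
Conditions: LiN(SiMe3)2 (1.1 equiv), THF, −78 °C; LiOOtBu (from t-BuOOH and LiN(SiMe3)2, THF, −78 °C), −78 → 0 °C; iPr3SiOTf, −78 → 0 °C; aq. NaHCO3, Et3N-deactivated silica
Reagents that add atoms: lithium tert-butyl peroxide, [Li+].[O-]OC(C)(C)C; triisopropylsilyl triflate, CC(C)[Si](OS(=O)(=O)C(F)(F)F)(C(C)C)C(C)C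
Why: Julia-type oxidation of the deprotonated alkyne by the electrophilic peroxide oxygen should give the ynolate, and the bulky silyl triflate should silylate it on oxygen to the siloxyalkyne and not on carbon to a silylketene.

Step 6
Reactants: 11 3-ethoxycyclobut-2-en-1-one
Product: 12 3-(benzyloxy)cyclobut-2-en-1-one
Conditions: BnOH (3 equiv), TsOH·H2O (5 mol%), toluene, 35 °C, reduced pressure to strip EtOH
Reagents that add atoms: benzyl alcohol, OCc1ccccc1
Why: Acid-catalysed vinylogous transesterification (addition–elimination at C3) driven by removal of ethanol should exchange the alkoxy group well below the temperature at which the ring opens, and it installs the only hydrogenolysable ether of the route.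

Step 7
Reactants: 10 5,7-dimethoxy-2-(4-methoxyphenyl)-3-{[(triisopropylsilyl)oxy]ethynyl}-4H-chromen-4-one; 12 3-(benzyloxy)cyclobut-2-en-1-one
Product: 17 3-[4-(benzyloxy)-2-hydroxy-6-(triisopropylsilyloxy)phenyl]-5,7-dimethoxy-2-(4-methoxyphenyl)-4H-chromen-4-one, via vinylketene 13 (not isolated), via vinylcyclobutenone 14 (not isolated), via dienylketene 15 (not isolated), via cyclohexadienone 16 (not isolated)
Conditions: 10 (1.0 equiv), 12 (1.5 equiv), toluene (0.3 M), argon, 80 °C, then 110 °C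
Reagents that add atoms: none
Why: Thermal 4π ring opening of 12 should give vinylketene 13, which adds [2+2] across the ynol ether to give 14 (forming C6''–C7'' and C4a''–C5'', ring A'' being numbered so that the ketene carbon becomes C7''); 14 opens by a second 4π step to dienylketene 15, which forms C7''–C8'' on closure to 16 and enolizes to phenol 17. The closest known reaction is the Danheiser benzannulation of cyclobutenones with siloxyalkynes to resorcinol monosilyl ethers. Ring A'' is closed by a 6π electrocyclization of the dienylketene, the reversible opening of 14 feeding the isomer whose ketene and vinyl termini are cis, and aromatization makes the cascade irreversible. No stereocentre is created, because the sp3 carbon of 14 is transient. The selectivity needed is the regiochemistry of the ketene–alkyne [2+2] step, secured by the polarization of the ynol ether: the alkyne carbon remote from oxygen, which carries the flavonyl group, is nucleophilic and bonds to the ketene carbonyl carbon, so the flavonyl ends between OH and OSi with the benzyloxy group para. The hindered aryl–C3 bond needs no coupling because it is present from the start as an unhindered sp–sp2 bond, and the chromone has no thermally reactive site under these conditions.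

Step 8
Reactants: 17 3-[4-(benzyloxy)-2-hydroxy-6-(triisopropylsilyloxy)phenyl]-5,7-dimethoxy-2-(4-methoxyphenyl)-4H-chromen-4-one
Product: 19 3-[4-(benzyloxy)-2,6-diisopropoxyphenyl]-5,7-dimethoxy-2-(4-methoxyphenyl)-4H-chromen-4-one, via resorcinol 18 (not isolated)
Conditions: CsF (1.5 equiv), DMF, rt; then Cs2CO3 (3 equiv), 2-bromopropane (6 equiv), 50 °C
Reagents that add atoms: 2-bromopropane, CC(C)Br
Why: Fluoride cleavage of the aryl silyl ether and Williamson alkylation of both phenoxides in one pot should cap the two oxygens flanking C6'' as isopropyl ethers, which survive hydrogenolysis and are removable by BCl3 at the end.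

Step 9
Reactants: 19 3-[4-(benzyloxy)-2,6-diisopropoxyphenyl]-5,7-dimethoxy-2-(4-methoxyphenyl)-4H-chromen-4-one
Product: 20 3-(4-hydroxy-2,6-diisopropoxyphenyl)-5,7-dimethoxy-2-(4-methoxyphenyl)-4H-chromen-4-one
Conditions: H2 (1 atm), Pd/C (10 wt%), EtOAc–MeOH, rt
Reagents that add atoms: none
Why: Hydrogenolysis of the single benzyl aryl ether should free only the oxygen para to C6'', since the tetrasubstituted chromone double bond and the methyl and isopropyl ethers are inert under these conditions.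

Step 10
Reactants: 20 3-(4-hydroxy-2,6-diisopropoxyphenyl)-5,7-dimethoxy-2-(4-methoxyphenyl)-4H-chromen-4-one
Product: 21 3-(3-acetyl-4-hydroxy-2,6-diisopropoxyphenyl)-5,7-dimethoxy-2-(4-methoxyphenyl)-4H-chromen-4-one
Conditions: Ac2O (3 equiv), BF3·OEt2 (3 equiv), CH2Cl2, 0 → 40 °C; then aq. NaOAc, MeOH, 50 °C
Reagents that add atoms: acetic anhydride, CC(=O)OC(C)=O
Why: BF3-mediated Friedel–Crafts C-acetylation (direct or by Fries rearrangement of the aryl acetate) should occur ortho to the free phenol, because the para position is blocked, the two ortho positions are equivalent and this ring is the most electron-rich arene present.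

Step 11
Reactants: 21 3-(3-acetyl-4-hydroxy-2,6-diisopropoxyphenyl)-5,7-dimethoxy-2-(4-methoxyphenyl)-4H-chromen-4-one; 22 4-isopropoxybenzoyl chloride
Product: 24 3-[5,7-diisopropoxy-2-(4-isopropoxyphenyl)-4-oxo-4H-chromen-6-yl]-5,7-dimethoxy-2-(4-methoxyphenyl)-4H-chromen-4-one, via diketone 23 (not isolated)
Conditions: LiN(SiMe3)2 (4 equiv), THF, −78 °C; 22 (1.1 equiv), −78 °C → rt; AcOH quench, then AcOH, H2SO4 (cat.), 90 °C
Reagents that add atoms: none
Why: C-aroylation of the acetophenone dianion (a Baker–Venkataraman-type route to the 1,3-diketone) followed by acid-catalysed cyclodehydration should close ring C'' in one sense only, because the sole free hydroxyl next to the acyl group is the one para to C6'', whereas a ring with both neighbouring hydroxyls free could also give the 3,8''-linked isomer.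

Step 12
Reactants: 24 3-[5,7-diisopropoxy-2-(4-isopropoxyphenyl)-4-oxo-4H-chromen-6-yl]-5,7-dimethoxy-2-(4-methoxyphenyl)-4H-chromen-4-one
Product: 25 3-[5,7-dihydroxy-2-(4-hydroxyphenyl)-4-oxo-4H-chromen-6-yl]-5-hydroxy-7-methoxy-2-(4-methoxyphenyl)-4H-chromen-4-one (CNP0273448.0)
Conditions: BCl3 (1 M in CH2Cl2, 10 equiv), CH2Cl2, −78 °C → rt; MeOH, then H2O
Reagents that add atoms: none
Why: BCl3 ether cleavage should remove the three isopropyl groups and, through the boron chelate with the C4 carbonyl, the peri 5-methyl group, while the unchelated 7- and 4'-methyl ethers are left in place.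

Compound list
1 | 2,4,6-trimethoxybenzaldehyde | COc1cc(OC)c(C=O)c(OC)c1 | starting material
2 | 4-ethynylanisole | C#Cc1ccc(OC)cc1 | starting material
3 | 1-(2,4,6-trimethoxyphenyl)-3-(4-methoxyphenyl)prop-2-yn-1-ol (racemic) | COc1ccc(C#CC(O)c2c(OC)cc(OC)cc2OC)cc1 | intermediate
4 | 1-(2,4,6-trimethoxyphenyl)-3-(4-methoxyphenyl)prop-2-yn-1-one | COc1ccc(C#CC(=O)c2c(OC)cc(OC)cc2OC)cc1 | intermediate
5 | 3-iodo-5,7-dimethoxy-2-(4-methoxyphenyl)-4H-chromen-4-one | COc1ccc(-c2oc3cc(OC)cc(OC)c3c(=O)c2I)cc1 | intermediate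
6 | trimethylsilylacetylene | C#C[Si](C)(C)C | starting material
7 | 5,7-dimethoxy-2-(4-methoxyphenyl)-3-[(trimethylsilyl)ethynyl]-4H-chromen-4-one | COc1ccc(-c2oc3cc(OC)cc(OC)c3c(=O)c2C#C[Si](C)(C)C)cc1 | intermediate (not isolated)
8 | 3-ethynyl-5,7-dimethoxy-2-(4-methoxyphenyl)-4H-chromen-4-one | COc1ccc(-c2oc3cc(OC)cc(OC)c3c(=O)c2C#C)cc1 | intermediate
9 | lithium 2-[5,7-dimethoxy-2-(4-methoxyphenyl)-4-oxo-4H-chromen-3-yl]ethyn-1-olate | COc1ccc(-c2oc3cc(OC)cc(OC)c3c(=O)c2C#C[O-])cc1.[Li+] | intermediate (not isolated)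
10 | 5,7-dimethoxy-2-(4-methoxyphenyl)-3-{[(triisopropylsilyl)oxy]ethynyl}-4H-chromen-4-one | COc1ccc(-c2oc3cc(OC)cc(OC)c3c(=O)c2C#CO[Si](C(C)C)(C(C)C)C(C)C)cc1 | intermediate
11 | 3-ethoxycyclobut-2-en-1-one | CCOC1=CC(=O)C1 | starting material
12 | 3-(benzyloxy)cyclobut-2-en-1-one | O=C1C=C(OCc2ccccc2)C1 | intermediate
13 | 3-(benzyloxy)buta-1,3-dien-1-one | O=C=CC(=C)OCc1ccccc1 | intermediate (not isolated)
14 | 4-[1-(benzyloxy)vinyl]-2-[5,7-dimethoxy-2-(4-methoxyphenyl)-4-oxo-4H-chromen-3-yl]-3-[(triisopropylsilyl)oxy]cyclobut-2-en-1-one (racemic) | COc1ccc(-c2oc3cc(OC)cc(OC)c3c(=O)c2C2=C(O[Si](C(C)C)(C(C)C)C(C)C)C(C(=C)OCc3ccccc3)C2=O)cc1 | intermediate (not isolated)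
15 | (3E)-5-(benzyloxy)-2-[5,7-dimethoxy-2-(4-methoxyphenyl)-4-oxo-4H-chromen-3-yl]-3-[(triisopropylsilyl)oxy]hexa-1,3,5-trien-1-one (ketene and vinyl termini cis) | COc1ccc(-c2oc3cc(OC)cc(OC)c3c(=O)c2C(=C=O)/C(O[Si](C(C)C)(C(C)C)C(C)C)=C\C(=C)OCc2ccccc2)cc1 | intermediate (not isolated)
16 | 5-(benzyloxy)-2-[5,7-dimethoxy-2-(4-methoxyphenyl)-4-oxo-4H-chromen-3-yl]-3-[(triisopropylsilyl)oxy]cyclohexa-2,4-dien-1-one | COc1ccc(-c2oc3cc(OC)cc(OC)c3c(=O)c2C2=C(O[Si](C(C)C)(C(C)C)C(C)C)C=C(OCc3ccccc3)CC2=O)cc1 | intermediate (not isolated)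
17 | 3-[4-(benzyloxy)-2-hydroxy-6-(triisopropylsilyloxy)phenyl]-5,7-dimethoxy-2-(4-methoxyphenyl)-4H-chromen-4-one | COc1ccc(-c2oc3cc(OC)cc(OC)c3c(=O)c2-c2c(O)cc(OCc3ccccc3)cc2O[Si](C(C)C)(C(C)C)C(C)C)cc1 | intermediate
18 | 3-[4-(benzyloxy)-2,6-dihydroxyphenyl]-5,7-dimethoxy-2-(4-methoxyphenyl)-4H-chromen-4-one | COc1ccc(-c2oc3cc(OC)cc(OC)c3c(=O)c2-c2c(O)cc(OCc3ccccc3)cc2O)cc1 | intermediate (not isolated)
19 | 3-[4-(benzyloxy)-2,6-diisopropoxyphenyl]-5,7-dimethoxy-2-(4-methoxyphenyl)-4H-chromen-4-one | COc1ccc(-c2oc3cc(OC)cc(OC)c3c(=O)c2-c2c(OC(C)C)cc(OCc3ccccc3)cc2OC(C)C)cc1 | intermediate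
20 | 3-(4-hydroxy-2,6-diisopropoxyphenyl)-5,7-dimethoxy-2-(4-methoxyphenyl)-4H-chromen-4-one | COc1ccc(-c2oc3cc(OC)cc(OC)c3c(=O)c2-c2c(OC(C)C)cc(O)cc2OC(C)C)cc1 | intermediate
21 | 3-(3-acetyl-4-hydroxy-2,6-diisopropoxyphenyl)-5,7-dimethoxy-2-(4-methoxyphenyl)-4H-chromen-4-one | COc1ccc(-c2oc3cc(OC)cc(OC)c3c(=O)c2-c2c(OC(C)C)cc(O)c(C(C)=O)c2OC(C)C)cc1 | intermediate
22 | 4-isopropoxybenzoyl chloride | CC(C)Oc1ccc(C(=O)Cl)cc1 | starting material
23 | 1-{3-[5,7-dimethoxy-2-(4-methoxyphenyl)-4-oxo-4H-chromen-3-yl]-6-hydroxy-2,4-diisopropoxyphenyl}-3-(4-isopropoxyphenyl)propane-1,3-dione | COc1ccc(-c2oc3cc(OC)cc(OC)c3c(=O)c2-c2c(OC(C)C)cc(O)c(C(=O)CC(=O)c3ccc(OC(C)C)cc3)c2OC(C)C)cc1 | intermediate (not isolated)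
24 | 3-[5,7-diisopropoxy-2-(4-isopropoxyphenyl)-4-oxo-4H-chromen-6-yl]-5,7-dimethoxy-2-(4-methoxyphenyl)-4H-chromen-4-one | COc1ccc(-c2oc3cc(OC)cc(OC)c3c(=O)c2-c2c(OC(C)C)cc3oc(-c4ccc(OC(C)C)cc4)cc(=O)c3c2OC(C)C)cc1 | intermediate
25 | 3-[5,7-dihydroxy-2-(4-hydroxyphenyl)-4-oxo-4H-chromen-6-yl]-5-hydroxy-7-methoxy-2-(4-methoxyphenyl)-4H-chromen-4-one | COc1ccc(-c2oc3cc(OC)cc(O)c3c(=O)c2-c2c(O)cc3oc(-c4ccc(O)cc4)cc(=O)c3c2O)cc1 | target

Total step count: 12. Longest linear sequence: 11 steps (steps 1–5 and 7–12; step 6 is a one-step branch to the cyclobutenone).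

Steps most likely to fail

1. Step 7. The vinylketene may be used up by self-condensation, or by acylating the product phenol, faster than the hindered and only moderately nucleophilic flavonyl ynol ether captures it. The ynol ether may also lose its silyl group on prolonged heating. The fallback abandons ring growth and makes the C3–C6'' bond by cross-coupling; it sets out from 5 and comes back at 24. Purchased apigenin is alkylated at O7 and O4' (2-bromopropane, K2CO3, DMF) to 5-hydroxy-7-isopropoxy-2-(4-isopropoxyphenyl)-4H-chromen-4-one F1. Iodination next to the chelated 5-hydroxyl (BnMe3N+ ICl2−, CaCO3, CH2Cl2–MeOH) should give 5-hydroxy-6-iodo-7-isopropoxy-2-(4-isopropoxyphenyl)-4H-chromen-4-one F2. Alkylation of the 5-hydroxyl (2-bromopropane, Cs2CO3, DMF, 60 °C) gives 6-iodo-5,7-diisopropoxy-2-(4-isopropoxyphenyl)-4H-chromen-4-one F3. Borylation (pinacolborane, PdCl2(MeCN)2, SPhos, Et3N, dioxane, 80 °C) gives 5,7-diisopropoxy-2-(4-isopropoxyphenyl)-6-(4,4,5,5-tetramethyl-1,3,2-dioxaborolan-2-yl)-4H-chromen-4-one F4. Suzuki–Miyaura coupling of F4 with 5 (Pd(OAc)2, SPhos, K3PO4, toluene–H2O, 100 °C) should then give 24.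

2. Step 5. The peroxide or the acetylide may attack the chromone (conjugate addition at C2 and ring opening), or the ynolate may be silylated on carbon. The fallback reaches the ynolate through an alkynyl sulfonate instead of by acetylide oxidation; it sets out from 8 and comes back at 10 by way of 9. Treatment of 8 with PhI(OH)OTs (CHCl3, reflux) should give {[5,7-dimethoxy-2-(4-methoxyphenyl)-4-oxo-4H-chromen-3-yl]ethynyl}(phenyl)iodonium tosylate F5. Collapse of F5 with CuOTf (cat., MeCN, rt) gives [5,7-dimethoxy-2-(4-methoxyphenyl)-4-oxo-4H-chromen-3-yl]ethynyl 4-methylbenzenesulfonate F6. MeLi (THF, −78 °C) attacks sulfur and releases ynolate 9, which is silylated with iPr3SiOTf to 10.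

3. Step 10. The Lewis acid may strip the isopropyl group next to the new acetyl group, which would free a second oxygen able to close ring C'', or the reaction may stop at the aryl acetate. The fallback builds the pyranone without any Friedel–Crafts step; it sets out from 20 and comes back at 24. Mono-iodination ortho to the phenol (NIS, 1.0 equiv, CH2Cl2, −40 → 0 °C) should give 3-(4-hydroxy-3-iodo-2,6-diisopropoxyphenyl)-5,7-dimethoxy-2-(4-methoxyphenyl)-4H-chromen-4-one F7. Carbonylative Sonogashira annulation of F7 with purchased 1-ethynyl-4-isopropoxybenzene (CO, 1 atm, PdCl2(PPh3)2, Et2NH, 60 °C) closes ring C'' through the only free hydroxyl and gives 24.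

Further compounds
F1 | step 7 | 5-hydroxy-7-isopropoxy-2-(4-isopropoxyphenyl)-4H-chromen-4-one | CC(C)Oc1ccc(-c2cc(=O)c3c(O)cc(OC(C)C)cc3o2)cc1
F2 | step 7 | 5-hydroxy-6-iodo-7-isopropoxy-2-(4-isopropoxyphenyl)-4H-chromen-4-one | CC(C)Oc1ccc(-c2cc(=O)c3c(O)c(I)c(OC(C)C)cc3o2)cc1
F3 | step 7 | 6-iodo-5,7-diisopropoxy-2-(4-isopropoxyphenyl)-4H-chromen-4-one | CC(C)Oc1ccc(-c2cc(=O)c3c(OC(C)C)c(I)c(OC(C)C)cc3o2)cc1
F4 | step 7 | 5,7-diisopropoxy-2-(4-isopropoxyphenyl)-6-(4,4,5,5-tetramethyl-1,3,2-dioxaborolan-2-yl)-4H-chromen-4-one | CC(C)Oc1ccc(-c2cc(=O)c3c(OC(C)C)c(B4OC(C)(C)C(C)(C)O4)c(OC(C)C)cc3o2)cc1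
F5 | step 5 | {[5,7-dimethoxy-2-(4-methoxyphenyl)-4-oxo-4H-chromen-3-yl]ethynyl}(phenyl)iodonium tosylate | COc1ccc(-c2oc3cc(OC)cc(OC)c3c(=O)c2C#C[I+]c2ccccc2)cc1.Cc1ccc(S(=O)(=O)[O-])cc1
F6 | step 5 | [5,7-dimethoxy-2-(4-methoxyphenyl)-4-oxo-4H-chromen-3-yl]ethynyl 4-methylbenzenesulfonate | COc1ccc(-c2oc3cc(OC)cc(OC)c3c(=O)c2C#COS(=O)(=O)c2ccc(C)cc2)cc1
F7 | step 10 | 3-(4-hydroxy-3-iodo-2,6-diisopropoxyphenyl)-5,7-dimethoxy-2-(4-methoxyphenyl)-4H-chromen-4-one | COc1ccc(-c2oc3cc(OC)cc(OC)c3c(=O)c2-c2c(OC(C)C)cc(O)c(I)c2OC(C)C)cc1
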